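**Assumption:** the given SMILES is the intended single enantiomer (five stereocentres; ring alkene Z, chlorovinyl Z, side-chain alkene E). The only protecting groups are a MOM ether and tert-butyl esters, both removed in the last step.

**Retrosynthetic overview**
1. The 14-membered ring is closed last by an intramolecular B-alkyl Suzuki coupling of the THF vinyl group (as its 9-BBN adduct) with a gem-dichloroalkene. This gives the Z-chloroalkene. The C3-ester bond to the THF is made intermolecularly beforehand.
2. The 2,5-trans-THF-3-ol core comes from furfural. Oxidative dearomatisation of the furan (Achmatowicz) gives a pyranone, and base-mediated ring contraction (5-endo oxa-Michael) gives the THF-3-one. A Roush anti-allylation sets the two carbinol centres, and cross-metathesis adds the E-trisubstituted side chain.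
3. The acid fragment is built from a methacrolein aldol adduct. RCM of its vinylacetate ester gives a six-membered lactone that fixes the Z-trisubstituted alkene. Weinreb opening and gem-dichloroolefination follow.
4. Ring-forming order: furan → pyranone (transient 6-ring) → THF; 6-membered lactone (transient, RCM); ester linkage (intermolecular); 14-membered macrocycle last.

**Step 1**
Reactants: 1 furfural
Product: 2 (1R,2R)-1-(furan-2-yl)-2-(methoxymethoxy)but-3-en-1-ol
Conditions: (E)-MOMOCH=CHCH2B(tartrate) (from allyl MOM ether, s-BuLi, B(OMe)3, then diisopropyl tartrate), toluene, 4 Å MS, –78 °C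
Reagents that add atoms: (E)-γ-(methoxymethoxy)allylboronate, COCO/C=C/CB1OC(C(=O)OC(C)C)C(C(=O)OC(C)C)O1 (tartrate enantiomer chosen to give the (R,R)-adduct)
Why: Roush γ-alkoxyallylboration proceeds through a closed chair transition state, so the (E)-reagent gives the anti-1,2-diol derivative and the tartrate sets the absolute configuration at both the carbinol and the ether carbon (these become T2 and C1′ of the target).

**Step 2**
Reactants: 3 3-methylbut-3-enoic acid
Product: 4 tert-butyl 3-methylbut-3-enoate
Conditions: Boc2O, DMAP (cat.), t-BuOH, 23 °C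
Reagents that add atoms: tert-butanol, CC(C)(C)O
Why: Boc2O/DMAP esterification gives the tert-butyl ester needed as the cross-metathesis partner and as an acid-labile carboxyl protecting group.

**Step 3**
Reactants: 2 and 4 (4 equiv)
Product: 5 tert-butyl (3E,5R,6R)-6-(furan-2-yl)-6-hydroxy-5-(methoxymethoxy)-3-methylhex-3-enoate
Conditions: Hoveyda–Grubbs II (5 mol%), 1,4-benzoquinone (10 mol%), CH2Cl2, 40 °C
Reagents that add atoms: none
Why: Cross-metathesis of the monosubstituted vinyl group with the 1,1-disubstituted olefin gives the thermodynamically favoured E-trisubstituted alkene (ethylene is lost), and benzoquinone suppresses Ru–H isomerisation into conjugation.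

**Step 4**
Reactants: 5
Product: 6 tert-butyl (3E,5R)-5-[(2R)-6-hydroxy-3-oxo-3,6-dihydro-2H-pyran-2-yl]-5-(methoxymethoxy)-3-methylpent-3-enoate (C6 anomeric mixture)
Conditions: NBS (1.0 equiv), NaHCO3, NaOAc·3H2O, THF/H2O 4:1, –5 → 0 °C
Reagents that add atoms: water, O (supplies the C6 hemiacetal oxygen)
Why: Achmatowicz oxidative dearomatisation: electrophilic bromination opens the electron-rich furan, which is far more reactive than the hindered trisubstituted alkene, and ring expansion gives the pyranone. The carbinol centre is untouched, so T2 keeps its (R) configuration, and the C6 anomeric centre is destroyed in the next step.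

**Step 5**
Reactants: 6
Product: 7 tert-butyl (3E,5R)-5-[(2R,5S)-5-formyl-3-oxooxolan-2-yl]-5-(methoxymethoxy)-3-methylpent-3-enoate
Conditions: Et3N (0.3 equiv), MeCN, 23 → 40 °C
Reagents that add atoms: none
Why: Proposed new method: base-catalysed ring–chain opening of the hemiacetal 6 gives the (Z)-α′-hydroxy-enone/enal, and 5-endo-trig oxa-Michael addition of the C2 hydroxyl onto C5 (β to the C3 ketone) gives the THF-3-one; because C5 (α to CHO) and C2 (α to the ketone) are epimerisable, the 2,5-trans isomer (side chain and CHO on opposite faces) is the thermodynamic product (expected ~3:1, separable at 8), the mild amine limits E1cB loss of the β-OMOM group, and the closest known chemistry is Achmatowicz ring–chain tautomerism plus 5-endo oxa-Michael closure of α′-hydroxy enones to THF-3-ones.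

**Step 6**
Reactants: 7
Product: 8 tert-butyl (3E,5R)-5-[(2R,5S)-3-oxo-5-vinyloxolan-2-yl]-5-(methoxymethoxy)-3-methylpent-3-enoate
Conditions: Ph3PCH3Br, KOt-Bu, THF, –78 → –20 °C
Reagents that add atoms: methyltriphenylphosphonium bromide, C[P+](c1ccccc1)(c1ccccc1)c1ccccc1.[Br-] (supplies the =CH2 unit)
Why: Wittig methylenation is selective for the aldehyde over the hindered ketone at low temperature and locks the C5 configuration as a vinyl group (later A/B of the chain).

**Step 7**
Reactants: 8
Product: 9 tert-butyl (3E,5R)-5-[(2S,3R,5S)-3-hydroxy-5-vinyloxolan-2-yl]-5-(methoxymethoxy)-3-methylpent-3-enoate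
Conditions: L-Selectride, THF, –78 °C
Reagents that add atoms: none
Why: The bulky hydride attacks the ketone anti to the adjacent C2 side chain (Felkin-type), delivering the C3 alcohol cis to that side chain, which is the T3 (R) configuration of the target.

**Step 8**
Reactants: 10 methacrolein
Product: 11 tert-butyl (R)-3-hydroxy-4-methylpent-4-enoate
Conditions: Cu(OTf)2 (5 mol%), Tol-BINAP (5.5 mol%; enantiomer giving the (R)-carbinol), TBAT (5 mol%), silyl ketene acetal, THF, –78 °C; then aq. NH4F
Reagents that add atoms: 1-tert-butoxy-1-(trimethylsiloxy)ethene, CC(C)(C)OC(=C)O[Si](C)(C)C (supplies CH2CO2tBu)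
Why: Carreira Cu(II)–BINAP catalytic Mukaiyama aldol sets the C3 carbinol (Ca of the target) in high ee.

**Step 9**
Reactants: 11 and 12 but-3-enoic acid (vinylacetic acid)
Product: 13 tert-butyl (R)-3-(but-3-enoyloxy)-4-methylpent-4-enoate
Conditions: EDC·HCl, DMAP (0.1 equiv), CH2Cl2, 0 °C
Reagents that add atoms: none
Why: Carbodiimide esterification at 0 °C with little DMAP limits isomerisation of the β,γ-unsaturated acyl group.

**Step 10**
Reactants: 13
Product: 14 tert-butyl 2-[(2R)-3-methyl-6-oxo-5,6-dihydro-2H-pyran-2-yl]acetate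
Conditions: Hoveyda–Grubbs II (5 mol%), 1,4-benzoquinone (10 mol%), toluene (0.01 M), 60 °C
Reagents that add atoms: none
Why: Ring-closing metathesis of the isopropenyl group with the vinylacetate forms the six-membered lactone, so the trisubstituted alkene is necessarily cis (Ca cis to E), which gives the Z geometry of the target; the carbinol centre is not touched.

**Step 11**
Reactants: 14
Product: 15 tert-butyl (3R,4Z)-3-hydroxy-7-[methoxy(methyl)amino]-4-methyl-7-oxohept-4-enoate
Conditions: MeNH(OMe)·HCl, AlMe3, CH2Cl2, 0 °C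
Reagents that add atoms: N,O-dimethylhydroxylamine, CNOC
Why: Aluminium-amide aminolysis (Weinreb–Basha) opens the lactone at the acyl–O bond, leaving the Ca–O bond and its configuration intact, and the hindered tert-butyl ester survives.

**Step 12**
Reactants: 15
Product: 16 tert-butyl (3R,4Z)-3-acetoxy-7-[methoxy(methyl)amino]-4-methyl-7-oxohept-4-enoate
Conditions: Ac2O, pyridine, DMAP (cat.), CH2Cl2, 0 °C
Reagents that add atoms: acetic anhydride, CC(=O)OC(C)=O
Why: Simple O-acetylation installs the C3 acetoxy group of the target without touching the stereocentre.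

**Step 13**
Reactants: 16
Product: 17 tert-butyl (3R,4Z)-3-acetoxy-4-methyl-7-oxohept-4-enoate
Conditions: DIBAL-H (1.2 equiv), THF, –78 °C
Reagents that add atoms: none
Why: The stable Weinreb tetrahedral intermediate gives the aldehyde on work-up; the acetate and tert-butyl ester are not reduced at –78 °C, and the crude β,γ-enal is used immediately.

**Step 14**
Reactants: 17
Product: 18 tert-butyl (3R,4Z)-3-acetoxy-8,8-dichloro-4-methylocta-4,7-dienoate
Conditions: PPh3 (3 equiv), CCl4, CH2Cl2, 0 → 23 °C
Reagents that add atoms: carbon tetrachloride, ClC(Cl)(Cl)Cl (supplies the CCl2 carbon)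
Why: Ramirez/Corey–Fuchs-type gem-dichloroolefination via Ph3P=CCl2 converts the aldehyde to the 1,1-dichloroalkene without disturbing the Z-alkene.

**Step 15**
Reactants: 18
Product: 19 (3R,4Z)-3-acetoxy-8,8-dichloro-4-methylocta-4,7-dienoic acid
Conditions: TFA/CH2Cl2 1:9, 0 °C, 1 h
Reagents that add atoms: none
Why: Acidolysis of the tert-butyl ester (isobutene lost) frees the acid needed for esterification; the allylic acetate and gem-dichloroalkene tolerate brief cold TFA.

**Step 16**
Reactants: 9 and 19
Product: 20 ester of 9 (at the C3-OH) with 19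
Conditions: 2,4,6-Cl3C6H2COCl, Et3N, THF, 0 °C; then 9, DMAP, toluene, 0 → 23 °C
Reagents that add atoms: none
Why: Yamaguchi esterification through the mixed anhydride joins the two fragments and forms the future lactone C(=O)–O bond, with low temperature and short DMAP exposure to limit β-acetoxy elimination.

**Step 17**
Reactants: 20
Product: 21 MOM-protected tert-butyl ester of the target (macrocycle)
Conditions: (a) 9-BBN dimer (0.6 equiv), THF, 23 °C; (b) add dropwise to PdCl2(dppf)·CH2Cl2 (15 mol%), AsPh3, Cs2CO3, THF/DMF/H2O, 50 °C (0.002 M)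
Reagents that add atoms: none (9-BBN supplies only H; boron leaves with Cl)
Why: Proposed new method: 9-BBN hydroborates only the monosubstituted vinyl group to give the primary alkyl-9-BBN, and Pd(0) inserts into the less hindered C–Cl of the gem-dichloroalkene, the one trans to the CH2 chain, so intramolecular B-alkyl Suzuki–Miyaura coupling forms the sp3–sp2 bond with retention and leaves the cis chlorine, giving the Z-chloroalkene within the 14-membered ring; the closest known chemistry is Danishefsky-type B-alkyl Suzuki macrocyclisation and stereoselective mono-coupling of 1,1-dichloroalkenes.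

**Step 18**
Reactants: 21
Product: 22 target (CID11123535)
Conditions: TFA/CH2Cl2 1:3, 0 → 23 °C, 2 h
Reagents that add atoms: none
Why: Acidolysis removes both the MOM ether and the tert-butyl ester in one operation, unmasking the C1′ allylic alcohol and the side-chain carboxylic acid without affecting any stereocentre.

**Compound list**
1 | furfural | O=Cc1ccco1 | starting material
2 | (1R,2R)-1-(furan-2-yl)-2-(methoxymethoxy)but-3-en-1-ol | O[C@@H](c1ccco1)[C@H](OCOC)C=C | intermediate
3 | 3-methylbut-3-enoic acid | C=C(C)CC(=O)O | starting material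
4 | tert-butyl 3-methylbut-3-enoate | C=C(C)CC(=O)OC(C)(C)C | intermediate
5 | tert-butyl (3E,5R,6R)-6-(furan-2-yl)-6-hydroxy-5-(methoxymethoxy)-3-methylhex-3-enoate | O[C@@H](c1ccco1)[C@H](OCOC)/C=C(\C)CC(=O)OC(C)(C)C | intermediate
6 | tert-butyl (3E,5R)-5-[(2R)-6-hydroxy-3-oxo-3,6-dihydro-2H-pyran-2-yl]-5-(methoxymethoxy)-3-methylpent-3-enoate | O=C1C=CC(O)O[C@@H]1[C@H](OCOC)/C=C(\C)CC(=O)OC(C)(C)C | intermediate
7 | tert-butyl (3E,5R)-5-[(2R,5S)-5-formyl-3-oxooxolan-2-yl]-5-(methoxymethoxy)-3-methylpent-3-enoate | O=C[C@@H]1CC(=O)[C@H](O1)[C@H](OCOC)/C=C(\C)CC(=O)OC(C)(C)C | intermediate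
8 | tert-butyl (3E,5R)-5-[(2R,5S)-3-oxo-5-vinyloxolan-2-yl]-5-(methoxymethoxy)-3-methylpent-3-enoate | C=C[C@@H]1CC(=O)[C@H](O1)[C@H](OCOC)/C=C(\C)CC(=O)OC(C)(C)C | intermediate
9 | tert-butyl (3E,5R)-5-[(2S,3R,5S)-3-hydroxy-5-vinyloxolan-2-yl]-5-(methoxymethoxy)-3-methylpent-3-enoate | C=C[C@@H]1C[C@@H](O)[C@H](O1)[C@H](OCOC)/C=C(\C)CC(=O)OC(C)(C)C | intermediate
10 | methacrolein | C=C(C)C=O | starting material
11 | tert-butyl (R)-3-hydroxy-4-methylpent-4-enoate | C=C(C)[C@H](O)CC(=O)OC(C)(C)C | intermediate
12 | but-3-enoic acid | C=CCC(=O)O | starting material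
13 | tert-butyl (R)-3-(but-3-enoyloxy)-4-methylpent-4-enoate | C=CCC(=O)O[C@@H](C(C)=C)CC(=O)OC(C)(C)C | intermediate
14 | tert-butyl 2-[(2R)-3-methyl-6-oxo-5,6-dihydro-2H-pyran-2-yl]acetate | O=C1CC=C(C)[C@@H](CC(=O)OC(C)(C)C)O1 | intermediate
15 | tert-butyl (3R,4Z)-3-hydroxy-7-[methoxy(methyl)amino]-4-methyl-7-oxohept-4-enoate | CON(C)C(=O)C/C=C(/C)[C@H](O)CC(=O)OC(C)(C)C | intermediate
16 | tert-butyl (3R,4Z)-3-acetoxy-7-[methoxy(methyl)amino]-4-methyl-7-oxohept-4-enoate | CON(C)C(=O)C/C=C(/C)[C@H](OC(C)=O)CC(=O)OC(C)(C)C | intermediate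
17 | tert-butyl (3R,4Z)-3-acetoxy-4-methyl-7-oxohept-4-enoate | O=CC/C=C(/C)[C@H](OC(C)=O)CC(=O)OC(C)(C)C | intermediate
18 | tert-butyl (3R,4Z)-3-acetoxy-8,8-dichloro-4-methylocta-4,7-dienoate | ClC(Cl)=CC/C=C(/C)[C@H](OC(C)=O)CC(=O)OC(C)(C)C | intermediate
19 | (3R,4Z)-3-acetoxy-8,8-dichloro-4-methylocta-4,7-dienoic acid | ClC(Cl)=CC/C=C(/C)[C@H](OC(C)=O)CC(=O)O | intermediate
20 | C3-O ester of 9 with 19 | C=C[C@@H]1C[C@@H](OC(=O)C[C@@H](OC(C)=O)/C(C)=C\CC=C(Cl)Cl)[C@H](O1)[C@H](OCOC)/C=C(\C)CC(=O)OC(C)(C)C | intermediate
21 | MOM ether/tert-butyl ester of the target (macrocycle) | CC(=O)O[C@@H]1CC(=O)O[C@@H]2C[C@@H](CC/C(Cl)=C/C/C=C\1C)O[C@@H]2[C@H](OCOC)/C=C(\C)CC(=O)OC(C)(C)C | intermediate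
22 | target, CID11123535 (C23H31ClO8) | CC(=O)O[C@@H]1CC(=O)O[C@@H]2C[C@@H](CC/C(Cl)=C/C/C=C\1C)O[C@@H]2[C@H](O)/C=C(\C)CC(=O)O | target

**Total steps:** 18.
**Longest linear sequence:** 11 steps (methacrolein 10 → 11 → 13 → 14 → 15 → 16 → 17 → 18 → 19 → 20 → 21 → 22).

**Three steps most likely to fail**
1. **Step 5 (ring contraction to the THF-3-one).** The pyranone may simply stay as the hemiacetal, or the 2,5-dr may be poor.
   - Fallback: reduce 6 with NaBH4/CeCl3 to the Z-ene-triol, protect the primary alcohol, and close the THF by Knight-type 5-endo iodoetherification (I2, NaHCO3) followed by Bu3SnH deiodination. Then oxidise the primary alcohol back to the aldehyde and rejoin at Step 6.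
2. **Step 7 (ketone reduction).** L-Selectride could favour attack from the face that puts the C3-OH trans to the C2 side chain, giving the wrong T3 epimer.
   - Fallback: accept the trans alcohol and invert it by Mitsunobu (p-nitrobenzoic acid, DEAD, PPh3) followed by K2CO3/MeOH.
3. **Step 17 (macro-Suzuki).** The gem-dichloroalkene may couple sluggishly, lose Z-selectivity, or the base may cleave or eliminate the β-acetoxy ester.
   - Fallback: close the ring by Yamaguchi macrolactonisation instead. Do an intermolecular Suzuki between the hydroborated, TES-protected 9 and the allyl ester of 18, then remove the allyl ester (Pd(PPh3)4, morpholine) and the TES group (PPTS, MeOH), and lactonise under high dilution.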